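Numbering: ring C = O1, C2 (bears ring A, 3,4-dihydroxy-5-methoxyphenyl), C3, C4 (OH), C5, C6 (bears CH2CH2–ring B, 4-hydroxy-3-methoxyphenyl). Chain C1/C3/C5 of the open precursors become ring C2/C4/C6.
Cuts: first the three O–benzyl bonds of a protected target, then O1–C2 of ring C (back to an open 1,3,5-triol). Next come chain C1–ring A (aldehyde + aryl Grignard) and chain C4–C5 (ring B propanal + four-carbon dienolate).
Enabling feature: C2 carries ring A directly, and the ring A oxygen at its 4-position sits para to C2. A positive charge at C2 is shared with that oxygen, so the O1–C2 bond can be made, broken and remade under acid.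
Forward: eugenol gives the ring B propanal, the chain grows by four carbons, the syn diol is masked, ring A is added and the triol is released. Ring C, the only ring made, then closes, and the benzyl groups come off last.
Stereochemistry: C6 comes from a BINOL–titanium catalysed vinylogous aldol (absolute control) and C4 from a 1,3-syn chelate-controlled reduction (relay from C6). C2 comes from chair and thermodynamic control in the ring closure (relay from C4 and C6). The target is 2,6-cis with an axial 4-hydroxyl, (2S,4S,6S).

Key step: step 12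

Assumption: the (R)-BINOL/Ti(OiPr)4 catalyst is taken to send the diene to the Re face of the unbranched ring B propanal, the usual sense of BINOL–titanium carbonyl additions; the antipodal ligand is equally available if the sense proves opposite.

Step 1
Reactants: 1 eugenol (4-allyl-2-methoxyphenol)
Product: 2 1-(benzyloxy)-2-methoxy-4-(prop-2-en-1-yl)benzene
Conditions: BnBr, K2CO3, acetone, reflux
Reagents that add atoms: benzyl bromide, BrCc1ccccc1
Why: Williamson ether synthesis on the phenoxide, giving a benzyl ether that should withstand the borane, hydride, organomagnesium and acid steps and leave at the end together with the ring A benzyl groups.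

Step 2
Reactants: 2 1-(benzyloxy)-2-methoxy-4-(prop-2-en-1-yl)benzene
Product: 4 3-[4-(benzyloxy)-3-methoxyphenyl]propan-1-ol, via B-alkyl-9-BBN adduct 3 (not isolated)
Conditions: 9-BBN, THF, 0 °C to rt; then 3 M NaOH, 30% H2O2, 0 °C to rt
Reagents that add atoms: hydrogen peroxide, OO
Why: Brown hydroboration–oxidation, in which the bulky dialkylborane places boron on the terminal allyl carbon so that oxidation should give only the primary alcohol.

Step 3
Reactants: 4 3-[4-(benzyloxy)-3-methoxyphenyl]propan-1-ol
Product: 5 3-[4-(benzyloxy)-3-methoxyphenyl]propanal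
Conditions: TEMPO (10 mol %), PhI(OAc)2, CH2Cl2, rt
Reagents that add atoms: none
Why: Oxoammonium (TEMPO/PhI(OAc)2) oxidation of a primary alcohol, which stops at the aldehyde and leaves the electron-rich arene and the benzyl ether alone.

Step 4
Reactants: 5 3-[4-(benzyloxy)-3-methoxyphenyl]propanal; 6 1,3-bis(trimethylsilyloxy)-1-methoxybuta-1,3-diene (Chan's diene)
Product: 8 methyl (5S)-7-[4-(benzyloxy)-3-methoxyphenyl]-5-hydroxy-3-oxoheptanoate, via bis-silylated aldol adduct 7 (not isolated)
Conditions: Ti(OiPr)4 (10 mol %), (R)-BINOL (10 mol %), LiCl (20 mol %), THF, 0 °C to rt; then TFA, wet THF, 0 °C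
Reagents that add atoms: none
Why: Catalytic enantioselective vinylogous Mukaiyama aldol addition, in which the BINOL–titanium Lewis acid binds the aldehyde and exposes its Re face to the terminal carbon of the diene, setting chain C5 (ring C6) as S before acid strips both silyl groups.

Step 5
Reactants: 8 methyl (5S)-7-[4-(benzyloxy)-3-methoxyphenyl]-5-hydroxy-3-oxoheptanoate
Product: 10 methyl (3S,5S)-7-[4-(benzyloxy)-3-methoxyphenyl]-3,5-dihydroxyheptanoate, via diethylboron chelate 9 (not isolated)
Conditions: Et2BOMe, THF/MeOH (4:1), −78 °C; NaBH4, −78 °C; aq NaHCO3 work-up, then MeOH azeotrope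
Reagents that add atoms: none
Why: Narasaka–Prasad reduction, in which boron ties the C5 oxygen and the C3 ketone into a six-membered half-chair with the C5 substituent equatorial and external hydride adds axially, so the 1,3-syn diol forms and chain C3 (ring C4) is set as S by relay from C5.

Step 6
Reactants: 10 methyl (3S,5S)-7-[4-(benzyloxy)-3-methoxyphenyl]-3,5-dihydroxyheptanoate
Product: 11 methyl 2-[(4S,6S)-6-{2-[4-(benzyloxy)-3-methoxyphenyl]ethyl}-2,2-dimethyl-1,3-dioxan-4-yl]acetate
Conditions: Me2C(OMe)2, PPTS (cat.), CH2Cl2, rt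
Reagents that add atoms: 2,2-dimethoxypropane, COC(C)(C)OC
Why: Acid-catalysed acetal exchange, in which the syn diol closes to a chair 1,3-dioxane with both side chains equatorial, forestalling δ-lactonisation and masking both hydroxyls for the hydride and Grignard steps.

Step 7
Reactants: 11 methyl 2-[(4S,6S)-6-{2-[4-(benzyloxy)-3-methoxyphenyl]ethyl}-2,2-dimethyl-1,3-dioxan-4-yl]acetate
Product: 13 2-[(4S,6S)-6-{2-[4-(benzyloxy)-3-methoxyphenyl]ethyl}-2,2-dimethyl-1,3-dioxan-4-yl]acetaldehyde, via aluminium hemiacetal 12 (not isolated)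
Conditions: i-Bu2AlH (1.05 equiv), toluene, −78 °C; then aq Rochelle salt
Reagents that add atoms: none
Why: Partial ester reduction with i-Bu2AlH, in which the tetrahedral aluminium hemiacetal persists at −78 °C and collapses to the aldehyde only on work-up, a standard operation on 3,5-acetonide esters of this type.

Step 8
Reactants: 14 5-bromo-2-hydroxy-3-methoxybenzaldehyde
Product: 16 5-bromo-3-methoxybenzene-1,2-diol, via aryl formate 15 (not isolated)
Conditions: 30% H2O2, 1 M NaOH, THF/H2O, 0 °C to rt, N2; then 1 M HCl
Reagents that add atoms: hydrogen peroxide, OO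
Why: Dakin oxidation of an ortho-hydroxybenzaldehyde (aryl migration to peroxide oxygen, then formate hydrolysis), chosen because bromine already sits para to the central oxygen, a position that bromination of 3-methoxycatechol or its ethers would miss in favour of the sites ortho and para to the outer oxygens.

Step 9
Reactants: 16 5-bromo-3-methoxybenzene-1,2-diol
Product: 17 1,2-bis(benzyloxy)-5-bromo-3-methoxybenzene
Conditions: BnBr (2.4 equiv), K2CO3, DMF, rt to 50 °C, N2
Reagents that add atoms: benzyl bromide, BrCc1ccccc1
Why: Double Williamson ether synthesis, which removes the acidic and oxidisable catechol protons before metalation and uses the same protecting group as ring B so that one final step frees all three phenols.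

Step 10
Reactants: 17 1,2-bis(benzyloxy)-5-bromo-3-methoxybenzene; 13 2-[(4S,6S)-6-{2-[4-(benzyloxy)-3-methoxyphenyl]ethyl}-2,2-dimethyl-1,3-dioxan-4-yl]acetaldehyde
Product: 19 1-[3,4-bis(benzyloxy)-5-methoxyphenyl]-2-[(4R,6S)-6-{2-[4-(benzyloxy)-3-methoxyphenyl]ethyl}-2,2-dimethyl-1,3-dioxan-4-yl]ethan-1-ol as both carbinol epimers (the dioxane C4 descriptor changes from S to R only through a CIP priority switch), via arylmagnesium bromide 18 (not isolated)
Conditions: Mg, THF, reflux (I2 to start); then 13, THF, −78 °C to 0 °C; aq NH4Cl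
Reagents that add atoms: none
Why: Grignard formation and 1,2-addition to an aldehyde, which makes the chain C1–ring A bond and needs no control at the new carbinol centre because both epimers pass through the same cation in step 12.

Step 11
Reactants: 19 1-[3,4-bis(benzyloxy)-5-methoxyphenyl]-2-[(4R,6S)-6-{2-[4-(benzyloxy)-3-methoxyphenyl]ethyl}-2,2-dimethyl-1,3-dioxan-4-yl]ethan-1-ol (both carbinol epimers)
Product: 20 (3S,5S)-1-[3,4-bis(benzyloxy)-5-methoxyphenyl]-7-[4-(benzyloxy)-3-methoxyphenyl]heptane-1,3,5-triol (both C1 epimers)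
Conditions: 1 M HCl, THF, rt
Reagents that add atoms: none
Why: Acid hydrolysis of an isopropylidene acetal, run in an aqueous medium so that any ionisation at the benzylic carbinol either returns the alcohol by capture of water or already leads towards the ring-closed ether of the next step.

Step 12
Reactants: 20 (3S,5S)-1-[3,4-bis(benzyloxy)-5-methoxyphenyl]-7-[4-(benzyloxy)-3-methoxyphenyl]heptane-1,3,5-triol (both C1 epimers)
Product: 22 (2S,4S,6S)-2-[3,4-bis(benzyloxy)-5-methoxyphenyl]-6-{2-[4-(benzyloxy)-3-methoxyphenyl]ethyl}oxan-4-ol, via benzylic cation 21 (not isolated)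
Conditions: Bi(OTf)3 (5 mol %), CH2Cl2 (0.01 M), 0 °C to rt
Reagents that add atoms: none
Why: Bi(OTf)3, helped by the triflic acid it sheds once water appears, turns the chain C1 hydroxyl of either epimer into a leaving group, and only this hydroxyl departs because cation 21 spreads its charge onto the para 4-benzyloxy oxygen of ring A (a para-quinone methide oxonium form) while the C3 and C5 carbinols are plain secondary alcohols, so the two epimers merge in one planar species. The C5 hydroxyl adds to the trigonal carbon in a 6-exo-trig closure that makes the O1–C2 bond and ring C, the closest known reaction type being the acid-catalysed dehydrative cycloetherification of 1-aryl-1,5-diols to 2,6-cis-2-aryltetrahydropyrans. The one new stereocentre, C2, is governed by the C4 and C6 centres through the chair: with the C6 side chain equatorial the C4 hydroxyl is axial, an axial ring A would meet it in a 1,3-diaxial contact, and ring A therefore ends up equatorial, which is the (2S) configuration. The 2,6-trans ether can escape that contact only by flipping to a chair with the C6 chain axial beside O1, which by conformational energies costs clearly more than the single axial hydroxyl of the cis ether, and since the C2–O1 bond of the product re-ionises under the same acid, trans material is fed back through 21 to the cis ether. Of the two free hydroxyls only the C5 one gives a lasting product, because closure by the C3 hydroxyl would give a strained oxetane that reopens to 21. The step needs capture to beat loss of a chain C2 proton and retro-Prins cleavage of the C2–C3 bond, which the proximity of the C5 hydroxyl, high dilution, low temperature and a low catalyst loading should secure.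

Step 13
Reactants: 22 (2S,4S,6S)-2-[3,4-bis(benzyloxy)-5-methoxyphenyl]-6-{2-[4-(benzyloxy)-3-methoxyphenyl]ethyl}oxan-4-ol
Product: 23 (2S,4S,6S)-2-(3,4-dihydroxy-5-methoxyphenyl)-6-[2-(4-hydroxy-3-methoxyphenyl)ethyl]oxan-4-ol (target)
Conditions: H2 (1 atm), 10% Pd/C, EtOAc/MeOH, rt; filtration and concentration under N2
Reagents that add atoms: none
Why: Heterogeneous catalytic hydrogenolysis, in which the three aryl benzyl ethers are unhindered primary benzylic C–O bonds that cleave quickly whereas the C2–O1 bond is a secondary, ring-held benzylic ether and reacts much more slowly in a neutral solvent, so stopping after three equivalents of H2 should leave ring C and all three stereocentres untouched.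

Compound list
1 | eugenol (4-allyl-2-methoxyphenol) | COc1cc(CC=C)ccc1O | starting material
2 | 1-(benzyloxy)-2-methoxy-4-(prop-2-en-1-yl)benzene | COc1cc(CC=C)ccc1OCc1ccccc1 | intermediate
3 | 9-{3-[4-(benzyloxy)-3-methoxyphenyl]propyl}-9-borabicyclo[3.3.1]nonane (not isolated) | COc1cc(CCCB2C3CCCC2CCC3)ccc1OCc1ccccc1 | intermediate
4 | 3-[4-(benzyloxy)-3-methoxyphenyl]propan-1-ol | COc1cc(CCCO)ccc1OCc1ccccc1 | intermediate
5 | 3-[4-(benzyloxy)-3-methoxyphenyl]propanal | COc1cc(CCC=O)ccc1OCc1ccccc1 | intermediate
6 | 1,3-bis(trimethylsilyloxy)-1-methoxybuta-1,3-diene | COC(O[Si](C)(C)C)=CC(=C)O[Si](C)(C)C | starting material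
7 | methyl (5S)-7-[4-(benzyloxy)-3-methoxyphenyl]-3,5-bis(trimethylsilyloxy)hept-2-enoate, enol ether geometry not defined (not isolated) | COc1cc(CC[C@H](O[Si](C)(C)C)CC(O[Si](C)(C)C)=CC(=O)OC)ccc1OCc1ccccc1 | intermediate
8 | methyl (5S)-7-[4-(benzyloxy)-3-methoxyphenyl]-5-hydroxy-3-oxoheptanoate | COc1cc(CC[C@H](O)CC(=O)CC(=O)OC)ccc1OCc1ccccc1 | intermediate
9 | methyl (5S)-7-[4-(benzyloxy)-3-methoxyphenyl]-5-[(diethylboranyl)oxy]-3-oxoheptanoate, boron chelated by the C3 ketone (not isolated) | COc1cc(CC[C@H](OB(CC)CC)CC(=O)CC(=O)OC)ccc1OCc1ccccc1 | intermediate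
10 | methyl (3S,5S)-7-[4-(benzyloxy)-3-methoxyphenyl]-3,5-dihydroxyheptanoate (syn diol) | COc1cc(CC[C@H](O)C[C@H](O)CC(=O)OC)ccc1OCc1ccccc1 | intermediate
11 | methyl 2-[(4S,6S)-6-{2-[4-(benzyloxy)-3-methoxyphenyl]ethyl}-2,2-dimethyl-1,3-dioxan-4-yl]acetate | COc1cc(CC[C@H]2C[C@@H](CC(=O)OC)OC(C)(C)O2)ccc1OCc1ccccc1 | intermediate
12 | diisobutylaluminium methyl hemiacetal of aldehyde 13, hemiacetal carbon not defined (not isolated) | COc1cc(CC[C@H]2C[C@@H](CC(OC)O[Al](CC(C)C)CC(C)C)OC(C)(C)O2)ccc1OCc1ccccc1 | intermediate
13 | 2-[(4S,6S)-6-{2-[4-(benzyloxy)-3-methoxyphenyl]ethyl}-2,2-dimethyl-1,3-dioxan-4-yl]acetaldehyde | COc1cc(CC[C@H]2C[C@@H](CC=O)OC(C)(C)O2)ccc1OCc1ccccc1 | intermediate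
14 | 5-bromo-2-hydroxy-3-methoxybenzaldehyde | COc1cc(Br)cc(C=O)c1O | starting material
15 | 5-bromo-2-hydroxy-3-methoxyphenyl formate (not isolated) | COc1cc(Br)cc(OC=O)c1O | intermediate
16 | 5-bromo-3-methoxybenzene-1,2-diol | COc1cc(Br)cc(O)c1O | intermediate
17 | 1,2-bis(benzyloxy)-5-bromo-3-methoxybenzene | COc1cc(Br)cc(OCc2ccccc2)c1OCc1ccccc1 | intermediate
18 | [3,4-bis(benzyloxy)-5-methoxyphenyl]magnesium bromide (not isolated) | COc1cc([Mg]Br)cc(OCc2ccccc2)c1OCc1ccccc1 | intermediate
19 | 1-[3,4-bis(benzyloxy)-5-methoxyphenyl]-2-[(4R,6S)-6-{2-[4-(benzyloxy)-3-methoxyphenyl]ethyl}-2,2-dimethyl-1,3-dioxan-4-yl]ethan-1-ol, both carbinol epimers | COc1cc(CC[C@H]2C[C@@H](CC(O)c3cc(OCc4ccccc4)c(OCc4ccccc4)c(OC)c3)OC(C)(C)O2)ccc1OCc1ccccc1 | intermediate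
20 | (3S,5S)-1-[3,4-bis(benzyloxy)-5-methoxyphenyl]-7-[4-(benzyloxy)-3-methoxyphenyl]heptane-1,3,5-triol, both C1 epimers | COc1cc(CC[C@H](O)C[C@H](O)CC(O)c2cc(OCc3ccccc3)c(OCc3ccccc3)c(OC)c2)ccc1OCc1ccccc1 | intermediate
21 | chain C1 benzylic cation derived from 20 (not isolated) | COc1cc(CC[C@H](O)C[C@H](O)C[CH+]c2cc(OCc3ccccc3)c(OCc3ccccc3)c(OC)c2)ccc1OCc1ccccc1 | intermediate
22 | (2S,4S,6S)-2-[3,4-bis(benzyloxy)-5-methoxyphenyl]-6-{2-[4-(benzyloxy)-3-methoxyphenyl]ethyl}oxan-4-ol | COc1cc(CC[C@H]2C[C@H](O)C[C@@H](c3cc(OCc4ccccc4)c(OCc4ccccc4)c(OC)c3)O2)ccc1OCc1ccccc1 | intermediate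
23 | (2S,4S,6S)-2-(3,4-dihydroxy-5-methoxyphenyl)-6-[2-(4-hydroxy-3-methoxyphenyl)ethyl]oxan-4-ol | COc1cc(CC[C@H]2C[C@H](O)C[C@@H](c3cc(O)c(O)c(OC)c3)O2)ccc1O | target

Total step count: 13. Longest linear sequence: 11 steps (steps 1–7 and 10–13, from eugenol). The ring A branch (steps 8 and 9) adds two steps.

Steps most likely to fail

**Step 12.**
- **Loss of the cation:** it may be lost before the C5 hydroxyl captures it. One path is proton loss from chain C2 to a styrene, followed by ionisation of the then allylic C3 hydroxyl. Others are retro-Prins cleavage of the C2–C3 bond and intermolecular Friedel–Crafts attack on the electron-rich rings. All of these grow if long equilibration is needed.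
- **Slow ionisation:** the 4-benzyloxy group is flanked on both sides and partly twisted out of conjugation.
- **Fallback:** ring closure at the ketone oxidation level followed by reduction, setting out from 19. Dess–Martin periodinane in CH2Cl2 should give 1-[3,4-bis(benzyloxy)-5-methoxyphenyl]-2-[(4S,6S)-6-{2-[4-(benzyloxy)-3-methoxyphenyl]ethyl}-2,2-dimethyl-1,3-dioxan-4-yl]ethan-1-one F1. Then 1 M HCl in THF should free (3S,5S)-1-[3,4-bis(benzyloxy)-5-methoxyphenyl]-7-[4-(benzyloxy)-3-methoxyphenyl]-3,5-dihydroxyheptan-1-one F2, which equilibrates with its six-membered hemiketal. Et3SiH with BF3·OEt2 in CH2Cl2/MeCN at −78 to −40 °C should reduce the derived cyclic oxocarbenium ion by axial hydride delivery, the established reductive route to 2,6-cis-tetrahydropyrans. The sequence comes back to the route at 22.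

**Step 4.**
- **Risk:** poor facial selectivity with an unbranched, enolisable aliphatic aldehyde, or a competing uncatalysed or silyl-cation-catalysed background addition. Either would erode the enantiomeric purity on which all later centres depend.
- **Fallback:** the carbinol centre is set by asymmetric hydrogenation instead of by C–C bond formation, setting out from 5. Roskamp homologation with ethyl diazoacetate and SnCl2 (cat.) in CH2Cl2 should give ethyl 5-[4-(benzyloxy)-3-methoxyphenyl]-3-oxopentanoate F3. Noyori hydrogenation with RuCl2[(S)-BINAP] under H2 in EtOH should give ethyl (3S)-5-[4-(benzyloxy)-3-methoxyphenyl]-3-hydroxypentanoate F4, without touching the benzyl ether. A crossed Claisen condensation with excess lithium enolate of methyl acetate (LDA, THF, −78 to −20 °C) comes back to the route at 8.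

**Step 13.**
- **Risk:** over-reduction, that is hydrogenolytic opening of ring C at the benzylic C2–O1 bond once the phenols are free, and air oxidation of the catechol during isolation.
- **Fallback:** non-reductive Lewis-acid debenzylation with a cation scavenger, setting out from 22. BCl3 and pentamethylbenzene in CH2Cl2 at −78 °C, followed by a MeOH quench, should cleave the three aryl benzyl ethers and leave the aryl methyl ethers. Any transient opening at C2 recloses to the same diequatorial ether. The sequence comes back to the route at 23 and makes no new compound (F0).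

Further compounds
F1 | step 12 | 1-[3,4-bis(benzyloxy)-5-methoxyphenyl]-2-[(4S,6S)-6-{2-[4-(benzyloxy)-3-methoxyphenyl]ethyl}-2,2-dimethyl-1,3-dioxan-4-yl]ethan-1-one | COc1cc(CC[C@H]2C[C@@H](CC(=O)c3cc(OCc4ccccc4)c(OCc4ccccc4)c(OC)c3)OC(C)(C)O2)ccc1OCc1ccccc1
F2 | step 12 | (3S,5S)-1-[3,4-bis(benzyloxy)-5-methoxyphenyl]-7-[4-(benzyloxy)-3-methoxyphenyl]-3,5-dihydroxyheptan-1-one | COc1cc(CC[C@H](O)C[C@H](O)CC(=O)c2cc(OCc3ccccc3)c(OCc3ccccc3)c(OC)c2)ccc1OCc1ccccc1
F3 | step 4 | ethyl 5-[4-(benzyloxy)-3-methoxyphenyl]-3-oxopentanoate | COc1cc(CCC(=O)CC(=O)OCC)ccc1OCc1ccccc1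
F4 | step 4 | ethyl (3S)-5-[4-(benzyloxy)-3-methoxyphenyl]-3-hydroxypentanoate | COc1cc(CC[C@H](O)CC(=O)OCC)ccc1OCc1ccccc1
F0 | step 13 | none | none
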